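The furanone ring is numbered O1, C2 (carbonyl), C3, C4, C5, with C6 the benzylidene carbon. Its O1–C2(=O) unit is treated as a molecule of carbon dioxide. The chain C3–C4–C5–C6 is first built as an acyclic β-alkynyl ketone, in which the future carbinol carbon is a ketone that acidifies C3 and the exocyclic C5=C6 alkene is still an alkyne. In one silver-catalysed operation the C3 enolate captures CO2 (C2–C3 bond) and the new carboxylate closes 5-exo-dig onto the alkyne (O1–C5 bond), giving the Z-benzylidene lactone. Dehydrogenation across C3–C4, enantioselective reduction of the activating ketone to the S carbinol and desilylation finish the synthesis.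

Key step: step 5

Remark: the carbinol stereocentre of the target is read as S (OH > furanone C3 > aryl > H), and ketone 4 is taken to be a catalogue compound.

Step 1
Reactants: 1 3-bromo-4-hydroxybenzaldehyde
Product: 2 3-bromo-4-(triisopropylsilyloxy)benzaldehyde
Conditions: iPr3SiCl (1.2 equiv), imidazole (2.5 equiv), DMF, 0 °C → rt
Reagents that add atoms: triisopropylsilyl chloride, CC(C)[Si](Cl)(C(C)C)C(C)C
Why: Imidazole-promoted O-silylation of the phenol (silyl ether protection); the bulky triisopropylsilyl aryl ether is chosen because it should survive amide bases, the alane, MTBD, DDQ and borane and still leave with fluoride at the end.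

Step 2
Reactants: 2 3-bromo-4-(triisopropylsilyloxy)benzaldehyde
Product: 3 (2-bromo-4-ethynylphenoxy)triisopropylsilane
Conditions: Me3SiCHN2 (1.2 equiv), LiN(iPr)2 (1.2 equiv), THF, −78 °C; then 2, −78 °C → rt
Reagents that add atoms: trimethylsilyldiazomethane, C[Si](C)(C)C=[N+]=[N-]
Why: Colvin rearrangement (aprotic Seyferth–Gilbert-type homologation): the lithiated silyldiazomethane adds to the aldehyde, Peterson-type loss of silanolate gives a diazoalkene that loses N2, and 1,2-hydrogen shift of the alkylidene carbene gives the terminal alkyne without exposing the aryl silyl ether to alkoxide or the aryl bromide to an alkyllithium.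

Step 3
Reactants: 4 1-(3,5-dibromo-4-methoxyphenyl)ethan-1-one; 2 3-bromo-4-(triisopropylsilyloxy)benzaldehyde
Product: 7 (E)-3-[3-bromo-4-(triisopropylsilyloxy)phenyl]-1-(3,5-dibromo-4-methoxyphenyl)prop-2-en-1-one, via lithium aldolate 5 (not isolated), via β-mesyloxy ketone 6 (not isolated)
Conditions: 4, LiN(SiMe3)2 (1.05 equiv), THF, −78 °C; then 2; then MsCl, Et3N, −78 °C → rt
Reagents that add atoms: none
Why: Directed aldol addition of the preformed lithium enolate followed by mesylation and E1cB elimination (a Claisen–Schmidt condensation run without hydroxide, which would cleave the para-formyl aryl silyl ether) should give the thermodynamically favoured E enone.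

Step 4
Reactants: 3 (2-bromo-4-ethynylphenoxy)triisopropylsilane; 7 (E)-3-[3-bromo-4-(triisopropylsilyloxy)phenyl]-1-(3,5-dibromo-4-methoxyphenyl)prop-2-en-1-one
Product: 9 rac-3,5-bis[3-bromo-4-(triisopropylsilyloxy)phenyl]-1-(3,5-dibromo-4-methoxyphenyl)pent-4-yn-1-one, via alkynyl(dimethyl)alane 8 (not isolated)
Conditions: 3 (1.3 equiv), AlMe3 (1.25 equiv), Et3N (10 mol %), toluene, 60 °C; then 7, toluene–Et2O, 0 °C → rt; aq. potassium sodium tartrate work-up
Reagents that add atoms: none
Why: Conjugate alkynylation of an s-cis enone by an alkynyl(dialkyl)alane through a six-membered transition state; the alane is made by amine-catalysed alumination of the terminal alkyne so that no alkyllithium meets the aryl bromides, and the new C4 stereocentre is formed racemic and removed in step 6.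

Step 5
Reactants: 9 rac-3,5-bis[3-bromo-4-(triisopropylsilyloxy)phenyl]-1-(3,5-dibromo-4-methoxyphenyl)pent-4-yn-1-one; 10 carbon dioxide
Product: 12 rac-(Z)-5-[3-bromo-4-(triisopropylsilyloxy)benzylidene]-4-[3-bromo-4-(triisopropylsilyloxy)phenyl]-3-(3,5-dibromo-4-methoxybenzoyl)dihydrofuran-2(3H)-one, via β-keto carboxylate salt 11 (not isolated)
Conditions: AgO2CPh (20 mol %), MTBD (4 equiv), CO2 (1.0 MPa), MeCN, 25 °C; then 1 M aq. HCl
Reagents that add atoms: carbon dioxide (10), O=C=O
Why: MTBD reversibly forms the C3 enolate of the aryl ketone, which adds to CO2 to give β-keto carboxylate 11 (C2–C3 bond); the silver catalyst π-activates the alkyne, the carboxylate oxygen adds anti across it at C5, and protonolysis of the C6–Ag bond releases the lactone (O1–C5 bond) and makes the otherwise reversible carboxylation productive. The closest known reaction type is the silver-catalysed carboxylation–cyclisation of alkyne-tethered aryl ketones with CO2 to (Z)-5-ylidene-3-acyl-γ-butyrolactones. The furanone ring closes 5-exo-dig. The Z geometry at C5=C6 (aryl cis to O1) follows from anti oxyargentation and retentive protonolysis; C3 is a β-dicarbonyl methine under thermodynamic control (trans to the C4 aryl group, or enolised), and both C3 and C4 are erased in step 6. The step needs carboxylate-oxygen attack to beat attack by the enolate oxygen (which would lead to a furan) and 5-exo to beat 6-endo closure at the aryl-bearing alkyne carbon: the CO2 pressure keeps the enolate carbon carboxylated, and the O–C(=O)–C3–C4–C5 tether favours the five-membered ring.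

Step 6
Reactants: 12 rac-(Z)-5-[3-bromo-4-(triisopropylsilyloxy)benzylidene]-4-[3-bromo-4-(triisopropylsilyloxy)phenyl]-3-(3,5-dibromo-4-methoxybenzoyl)dihydrofuran-2(3H)-one
Product: 13 (Z)-5-[3-bromo-4-(triisopropylsilyloxy)benzylidene]-4-[3-bromo-4-(triisopropylsilyloxy)phenyl]-3-(3,5-dibromo-4-methoxybenzoyl)furan-2(5H)-one
Conditions: DDQ (1.5 equiv), 1,4-dioxane, 80 °C
Reagents that add atoms: none
Why: DDQ dehydrogenation of the enolised β-keto lactone: hydride abstraction from C4–H, which is benzylic to the para-silyloxyaryl ring and allylic to both the enol and the C5=C6 enol ether, then loss of the enol proton, should give the fully conjugated furan-2(5H)-one and remove both stereocentres without touching the Z alkene.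

Step 7
Reactants: 13 (Z)-5-[3-bromo-4-(triisopropylsilyloxy)benzylidene]-4-[3-bromo-4-(triisopropylsilyloxy)phenyl]-3-(3,5-dibromo-4-methoxybenzoyl)furan-2(5H)-one
Product: 14 (Z)-5-[3-bromo-4-(triisopropylsilyloxy)benzylidene]-4-[3-bromo-4-(triisopropylsilyloxy)phenyl]-3-[(S)-(3,5-dibromo-4-methoxyphenyl)(hydroxy)methyl]furan-2(5H)-one
Conditions: 2-methyl-CBS-oxazaborolidine (0.5 equiv, enantiomer as required for the S carbinol), BH3·SMe2 (1.2 equiv), THF, −30 °C; then H2O work-up
Reagents that add atoms: none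
Why: Corey–Bakshi–Shibata reduction: the ketone should bind the oxazaborolidine boron anti to its larger substituent, taken to be the twisted, tetrasubstituted furanone carbon C3 (flanked by C2=O and the C4 aryl group) rather than the coplanar unhindered aryl ring, so that the appropriate enantiomer of the catalyst delivers hydride to the face that gives the S carbinol, while catalysed 1,2-reduction should outrun conjugate reduction at C4, hydroboration of the hindered alkenes and reduction of the lactone.

Step 8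
Reactants: 14 (Z)-5-[3-bromo-4-(triisopropylsilyloxy)benzylidene]-4-[3-bromo-4-(triisopropylsilyloxy)phenyl]-3-[(S)-(3,5-dibromo-4-methoxyphenyl)(hydroxy)methyl]furan-2(5H)-one
Product: 15 (Z)-5-(3-bromo-4-hydroxybenzylidene)-4-(3-bromo-4-hydroxyphenyl)-3-[(S)-(3,5-dibromo-4-methoxyphenyl)(hydroxy)methyl]furan-2(5H)-one
Conditions: Bu4NF (2.5 equiv), AcOH (2.5 equiv), THF, 0 °C
Reagents that add atoms: none
Why: Fluoride cleavage of the two aryl silyl ethers, buffered with acetic acid so that the phenols, the enol lactone and the allylic-benzylic carbinol meet neither strong base nor strong acid; the stereocentre is not involved.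

Compound list
1 | 3-bromo-4-hydroxybenzaldehyde | O=Cc1ccc(O)c(Br)c1 | starting material
2 | 3-bromo-4-(triisopropylsilyloxy)benzaldehyde | O=Cc1ccc(O[Si](C(C)C)(C(C)C)C(C)C)c(Br)c1 | intermediate
3 | (2-bromo-4-ethynylphenoxy)triisopropylsilane | C#Cc1ccc(O[Si](C(C)C)(C(C)C)C(C)C)c(Br)c1 | intermediate
4 | 1-(3,5-dibromo-4-methoxyphenyl)ethan-1-one | CC(=O)c1cc(Br)c(OC)c(Br)c1 | starting material
5 | lithium aldolate of 4 and 2 (racemic, not isolated) | [Li+].[O-]C(CC(=O)c1cc(Br)c(OC)c(Br)c1)c1ccc(O[Si](C(C)C)(C(C)C)C(C)C)c(Br)c1 | intermediate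
6 | β-mesyloxy ketone (racemic, not isolated) | CS(=O)(=O)OC(CC(=O)c1cc(Br)c(OC)c(Br)c1)c1ccc(O[Si](C(C)C)(C(C)C)C(C)C)c(Br)c1 | intermediate
7 | (E)-3-[3-bromo-4-(triisopropylsilyloxy)phenyl]-1-(3,5-dibromo-4-methoxyphenyl)prop-2-en-1-one | O=C(/C=C/c1ccc(O[Si](C(C)C)(C(C)C)C(C)C)c(Br)c1)c1cc(Br)c(OC)c(Br)c1 | intermediate
8 | {[3-bromo-4-(triisopropylsilyloxy)phenyl]ethynyl}dimethylalane (not isolated) | C[Al](C)C#Cc1ccc(O[Si](C(C)C)(C(C)C)C(C)C)c(Br)c1 | intermediate
9 | rac-3,5-bis[3-bromo-4-(triisopropylsilyloxy)phenyl]-1-(3,5-dibromo-4-methoxyphenyl)pent-4-yn-1-one | O=C(CC(C#Cc1ccc(O[Si](C(C)C)(C(C)C)C(C)C)c(Br)c1)c1ccc(O[Si](C(C)C)(C(C)C)C(C)C)c(Br)c1)c1cc(Br)c(OC)c(Br)c1 | intermediate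
10 | carbon dioxide | O=C=O | starting material
11 | MTBD-H+ salt of the racemic 2-aroyl-3-aryl-5-arylpent-4-ynoate (C3-carboxylated 9, not isolated) | [O-]C(=O)C(C(=O)c1cc(Br)c(OC)c(Br)c1)C(C#Cc1ccc(O[Si](C(C)C)(C(C)C)C(C)C)c(Br)c1)c1ccc(O[Si](C(C)C)(C(C)C)C(C)C)c(Br)c1.CN1CCCN2CCC[NH+]=C12 | intermediate
12 | rac-(Z)-5-[3-bromo-4-(triisopropylsilyloxy)benzylidene]-4-[3-bromo-4-(triisopropylsilyloxy)phenyl]-3-(3,5-dibromo-4-methoxybenzoyl)dihydrofuran-2(3H)-one (C3 epimers and enol tautomer interconvert) | O=C(c1cc(Br)c(OC)c(Br)c1)C1C(=O)O/C(=C\c2ccc(O[Si](C(C)C)(C(C)C)C(C)C)c(Br)c2)C1c1ccc(O[Si](C(C)C)(C(C)C)C(C)C)c(Br)c1 | intermediate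
13 | (Z)-5-[3-bromo-4-(triisopropylsilyloxy)benzylidene]-4-[3-bromo-4-(triisopropylsilyloxy)phenyl]-3-(3,5-dibromo-4-methoxybenzoyl)furan-2(5H)-one | O=C(c1cc(Br)c(OC)c(Br)c1)C1=C(c2ccc(O[Si](C(C)C)(C(C)C)C(C)C)c(Br)c2)/C(=C/c2ccc(O[Si](C(C)C)(C(C)C)C(C)C)c(Br)c2)OC1=O | intermediate
14 | (Z)-5-[3-bromo-4-(triisopropylsilyloxy)benzylidene]-4-[3-bromo-4-(triisopropylsilyloxy)phenyl]-3-[(S)-(3,5-dibromo-4-methoxyphenyl)(hydroxy)methyl]furan-2(5H)-one | COc1c(Br)cc([C@H](O)C2=C(c3ccc(O[Si](C(C)C)(C(C)C)C(C)C)c(Br)c3)/C(=C/c3ccc(O[Si](C(C)C)(C(C)C)C(C)C)c(Br)c3)OC2=O)cc1Br | intermediate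
15 | (Z)-5-(3-bromo-4-hydroxybenzylidene)-4-(3-bromo-4-hydroxyphenyl)-3-[(S)-(3,5-dibromo-4-methoxyphenyl)(hydroxy)methyl]furan-2(5H)-one | COc1c(Br)cc([C@H](O)C2=C(c3ccc(O)c(Br)c3)/C(=C/c3ccc(O)c(Br)c3)OC2=O)cc1Br | target

Total step count: 8. Longest linear sequence: 7 steps (1 → 2 → 7 → 9 → 12 → 13 → 14 → 15; the branch 2 → 3 joins at step 4).

Steps most likely to fail

Step 5. The guanidine base may isomerise the propargylic, benzylic C4–H/alkyne unit of 9 to an allene before carboxylation, or the ring may close through the enolate oxygen instead of the carboxylate. The fallback makes the two bonds in two separate operations. It sets out from 9: kinetic deprotonation with LiN(SiMe3)2 (2.2 equiv, THF, −78 °C) and C-acylation with di-tert-butyl dicarbonate should give the tert-butyl β-keto ester F1. Ph3PAuCl/AgOSO2CF3 (5 mol % each, CH2Cl2, rt) should then add the ester carbonyl oxygen 5-exo-dig to the alkyne with loss of 2-methylpropene. The route is rejoined at 12.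

Step 7. Facial discrimination between two sp2 substituents on the ketone may be poor, and hydride may be delivered to C4 of the alkylidene-1,3-dicarbonyl system instead of the ketone. The fallback replaces asymmetric induction by resolution. It sets out from 13: Luche reduction (NaBH4, CeCl3·7H2O, MeOH–THF, −40 °C) should give the racemic carbinol F4 by 1,2-addition. F4 is separated by preparative chromatography on a chiral stationary phase; the S enantiomer is 14, where the route is rejoined. The (R)-carbinol F5 is oxidised back to 13 with MnO2 (CH2Cl2, rt) and recycled.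

Step 6. Hydride abstraction may be slow, or the quinone may attack the electron-rich C5=C6 enol ether and over-oxidise. The fallback uses selenoxide syn-elimination. It sets out from 12: selenenylation at C3 (PhSeCl, pyridine, CH2Cl2, 0 °C) should give the C3 phenylselanyl keto lactone F2, with selenium entering trans to the C4 aryl group. Oxidation (30% aq. H2O2, CH2Cl2, 0 °C → rt) should give the selenoxide F3, which eliminates with the cis C4–H. The route is rejoined at 13.

Further compounds
F1 | step 5 | tert-butyl 2-(3,5-dibromo-4-methoxybenzoyl)-3,5-bis[3-bromo-4-(triisopropylsilyloxy)phenyl]pent-4-ynoate (racemic) | CC(C)(C)OC(=O)C(C(=O)c1cc(Br)c(OC)c(Br)c1)C(C#Cc1ccc(O[Si](C(C)C)(C(C)C)C(C)C)c(Br)c1)c1ccc(O[Si](C(C)C)(C(C)C)C(C)C)c(Br)c1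
F2 | step 6 | 3-(phenylselanyl) derivative of keto lactone 12 (racemic) | O=C(c1cc(Br)c(OC)c(Br)c1)C1([Se]c2ccccc2)C(=O)O/C(=C\c2ccc(O[Si](C(C)C)(C(C)C)C(C)C)c(Br)c2)C1c1ccc(O[Si](C(C)C)(C(C)C)C(C)C)c(Br)c1
F3 | step 6 | selenoxide of F2 (racemic) | O=C(c1cc(Br)c(OC)c(Br)c1)C1([Se](=O)c2ccccc2)C(=O)O/C(=C\c2ccc(O[Si](C(C)C)(C(C)C)C(C)C)c(Br)c2)C1c1ccc(O[Si](C(C)C)(C(C)C)C(C)C)c(Br)c1
F4 | step 7 | racemic carbinol (rac-14) | COc1c(Br)cc(C(O)C2=C(c3ccc(O[Si](C(C)C)(C(C)C)C(C)C)c(Br)c3)/C(=C/c3ccc(O[Si](C(C)C)(C(C)C)C(C)C)c(Br)c3)OC2=O)cc1Br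
F5 | step 7 | (R)-carbinol (enantiomer of 14) | COc1c(Br)cc([C@@H](O)C2=C(c3ccc(O[Si](C(C)C)(C(C)C)C(C)C)c(Br)c3)/C(=C/c3ccc(O[Si](C(C)C)(C(C)C)C(C)C)c(Br)c3)OC2=O)cc1Br
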